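**Retrosynthetic overview** (chroman atoms unprimed, hydrindenone atoms primed)

1. The target is cut at the sp3–sp2 bond C2–CH2/C6′ into chromanylmethyl iodide 10 and vinylogous acyl triflate 24 (nickel reductive coupling, step 14). The side-chain tertiary alcohol is made last by Markovnikov hydration of a methallyl group (step 15).
2. The pyran ring is annulated onto commercial 4-iodo-3-methylanisole in one Pd/norbornene relay with iodo alcohol 6: C4–C4a first, then ring closure through O1–C8a. C2 comes from (R)-2-methylglycidol.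
3. Enabling feature: C8a lies between C8 (CH3, the single blocked ortho position a norbornene relay needs) and C4a (C–H), and O1 is held three sp3 carbons (C2–C3–C4) away from C4a. Ortho alkylation therefore places the alkoxide for a six-membered ipso C–O closure.
4. Hydrindenone: an auxiliary-controlled intramolecular keteniminium–alkene [2+2] cycloaddition sets both quaternary centres C3a′/C7a′ (step 10). A two-carbon ring expansion (C-acylation, retro-Claisen/Claisen) gives the 1,3-dione 23, which is triflated regioselectively.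
5. Ring order: pyran ring on the arene (step 5); cyclopentane and cyclobutane together (step 10), then the cyclohexane ring (step 12); union (step 14).

Key step: step 5

Assumption: compounds 1, 7, 11, 12, 14 and 19 are taken as commercial, and the enantiomer of the auxiliary that furnishes the (1S,5S) cyclobutanone in step 10 is the one used.

**Route**

Step 1
Reactants: 1 (R)-2-methylglycidol, [(2R)-2-methyloxiran-2-yl]methanol
Product: 2 tert-butyldimethyl{[(2S)-2-methyloxiran-2-yl]methoxy}silane
Conditions: TBSCl, imidazole, CH2Cl2, 0 °C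
Reagents that add atoms: tert-butyldimethylsilyl chloride, CC(C)(C)[Si](C)(C)Cl
Why: Silylation of the primary alcohol masks the hydroxymethyl arm without touching the epoxide stereocentre, whose descriptor changes from R to S only because the CIP ranking changes.

Step 2
Reactants: 2 tert-butyldimethyl{[(2S)-2-methyloxiran-2-yl]methoxy}silane
Product: 3 (2S)-1-[(tert-butyldimethylsilyl)oxy]-2-methylpent-4-en-2-ol
Conditions: CH2=CHMgBr, CuI (10 mol %), THF, −40 → 0 °C; then H2O
Reagents that add atoms: vinylmagnesium bromide, C=C[Mg]Br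
Why: Copper-catalysed Grignard opening of a 2,2-disubstituted epoxide is an SN2 attack at the unsubstituted CH2 terminus, so no bond at the quaternary stereocentre is broken.

Step 3
Reactants: 3 (2S)-1-[(tert-butyldimethylsilyl)oxy]-2-methylpent-4-en-2-ol
Product: 5 (3S)-4-[(tert-butyldimethylsilyl)oxy]-3-methylbutane-1,3-diol, via ozonide 4 (not isolated)
Conditions: O3, CH2Cl2, −78 °C; then NaBH4, MeOH, −78 → 0 °C
Reagents that add atoms: ozone, [O-][O+]=O
Why: Ozonolysis with reductive NaBH4 work-up shortens the allyl arm to the 2-hydroxyethyl arm (future C3–C4) and involves no stereocentre.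

Step 4
Reactants: 5 (3S)-4-[(tert-butyldimethylsilyl)oxy]-3-methylbutane-1,3-diol
Product: 6 (2S)-1-[(tert-butyldimethylsilyl)oxy]-4-iodo-2-methylbutan-2-ol
Conditions: PPh3, I2, imidazole, CH2Cl2, 0 °C
Reagents that add atoms: iodine, II
Why: Appel iodination converts only the unhindered primary alcohol (SN2 on the alkoxyphosphonium ion) and should leave the tertiary alcohol and the silyl ether untouched.

Step 5
Reactants: 6 (2S)-1-[(tert-butyldimethylsilyl)oxy]-4-iodo-2-methylbutan-2-ol; 7 4-iodo-3-methylanisole (1-iodo-4-methoxy-2-methylbenzene)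
Product: 8 tert-butyl{[(2S)-6-methoxy-2,8-dimethyl-3,4-dihydro-2H-chromen-2-yl]methoxy}dimethylsilane
Conditions: Pd(OAc)2 (10 mol %), XPhos (20 mol %), norbornene (2 equiv), Cs2CO3 (3 equiv), MeCN, 80 °C
Reagents that add atoms: none
Why: Proposed new method: oxidative addition of 7 to zerovalent palladium, norbornene insertion and palladation of the only free ortho C–H (C4a; the other ortho carbon C8 carries CH3) should give an aryl–norbornyl palladacycle, which takes up the primary C–I bond of 6 by SN2-type oxidative addition to tetravalent palladium and forms C4–C4a by reductive elimination; with both ortho positions then filled, norbornene is expelled by β-carbon elimination and the divalent arylpalladium is intercepted by the tethered tertiary alkoxide, C–O reductive elimination forming O1–C8a. The closest known reactions are the Catellani ortho-alkylation/ipso-amination of aryl iodides with bromoalkylamines (tetrahydroquinolines), the Pd/norbornene annulation of aryl iodides with epoxides, which ends in the same ipso C–O reductive elimination but gives the five-membered dihydrobenzofuran, and the Buchwald–Hartwig-type intramolecular etherification of tertiary alcohols; new here is a γ-iodo tertiary alcohol as the bifunctional partner, so that the ipso C–O step closes a six-membered ring. The pyran ring is closed by reductive elimination from a seven-membered aryl(alkoxo)palladium chelate, formally a 6-exo attack of O1 on the ipso carbon. No stereocentre is formed: C2 is carried in from 6 and none of its four bonds is touched, so its configuration should be retained. The step needs site selectivity (alkylation at C4a only, secured by the C8 methyl group and the norbornene relay), the right order of events (C–C before C–O, secured because the di-ortho-substituted arylpalladium arises only after alkylation and a hindered tertiary alcohol should not couple intermolecularly with 7 at this temperature) and clean termination (the tertiary alkoxide has no carbinol hydrogen, so β-hydride reduction of the arylpalladium is excluded, and the second oxygen is masked as the silyl ether).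

Step 6
Reactants: 8 tert-butyl{[(2S)-6-methoxy-2,8-dimethyl-3,4-dihydro-2H-chromen-2-yl]methoxy}dimethylsilane
Product: 9 [(2S)-6-methoxy-2,8-dimethyl-3,4-dihydro-2H-chromen-2-yl]methanol
Conditions: Bu4NF, THF, 25 °C
Reagents that add atoms: none
Why: Fluoride-mediated desilylation frees the primary alcohol; the aryl alkyl ether and the quaternary stereocentre are inert.

Step 7
Reactants: 9 [(2S)-6-methoxy-2,8-dimethyl-3,4-dihydro-2H-chromen-2-yl]methanol
Product: 10 (2S)-2-(iodomethyl)-6-methoxy-2,8-dimethyl-3,4-dihydro-2H-chromene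
Conditions: PPh3, I2, imidazole, toluene, 90 °C
Reagents that add atoms: iodine, II
Why: Appel iodination of the neopentyl-type primary alcohol under forcing conditions should give the radical precursor, and the fully substituted C2 cannot epimerise.

Step 8
Reactants: 11 trans-2,5-dimethylpyrrolidine, whichever enantiomer leads to (1S,5S)-18; 12 propanoyl chloride
Product: 13 1-(trans-2,5-dimethylpyrrolidin-1-yl)propan-1-one
Conditions: Et3N, CH2Cl2, 0 °C
Reagents that add atoms: none
Why: N-Acylation of the secondary amine installs the C2-symmetric auxiliary that is to control the cycloaddition.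

Step 9
Reactants: 13 1-(trans-2,5-dimethylpyrrolidin-1-yl)propan-1-one; 14 5-bromo-2-methylpent-1-ene
Product: 15 1-(trans-2,5-dimethylpyrrolidin-1-yl)-2,6-dimethylhept-6-en-1-one (mixture of C2 epimers)
Conditions: LiN(iPr)2, THF, −78 °C; then 14, DMPU, −78 → 0 °C
Reagents that add atoms: none
Why: Amide enolate alkylation (SN2) with the primary bromide attaches the alkenyl chain, and the new α-stereocentre is irrelevant because it becomes sp2 in the next step.

Step 10
Reactants: 15 1-(trans-2,5-dimethylpyrrolidin-1-yl)-2,6-dimethylhept-6-en-1-one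
Product: 18 (1S,5S)-1,5-dimethylbicyclo[3.2.0]heptan-6-one, via keteniminium triflate 16 (not isolated), via cyclobutaniminium triflate 17 (not isolated)
Conditions: Tf2O, 2,4,6-collidine, ClCH2CH2Cl, 0 → 80 °C; then aq. NaHCO3, 25 °C
Reagents that add atoms: water, O
Why: Intramolecular keteniminium–alkene [2+2] cycloaddition, in which the electrophilic central carbon of 16 bonds to the CH2 terminus of the 1,1-disubstituted alkene and the ring closes at the tertiary cation, should create both quaternary centres at once, cis by the constraint of the fused four-membered ring and with the absolute sense set by the C2-symmetric pyrrolidine, whose methyl groups shield one face of the keteniminium.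

Step 11
Reactants: 18 (1S,5S)-1,5-dimethylbicyclo[3.2.0]heptan-6-one; 19 4-methylpent-4-enoic acid
Product: 21 (1S,5S)-1,5-dimethyl-7-(4-methylpent-4-enoyl)bicyclo[3.2.0]heptan-6-one (C7 epimers and enol), via acyl imidazole 20 (not isolated)
Conditions: 19, 1,1'-carbonyldiimidazole, THF, 25 °C; separately 18, LiN(SiMe3)2 (2.1 equiv), THF, −78 °C; combine, −78 → −20 °C; aq. NH4Cl
Reagents that add atoms: none
Why: Claisen-type C-acylation of the lithium enolate (only C7 is enolisable) by the acyl imidazole should give the 2-acylcyclobutanone, held as its chelated enolate until work-up, and the new C7 centre is inconsequential because it is destroyed in step 12.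

Step 12
Reactants: 21 (1S,5S)-1,5-dimethyl-7-(4-methylpent-4-enoyl)bicyclo[3.2.0]heptan-6-one
Product: 23 (3aS,7aS)-3a,7a-dimethyl-5-(2-methylprop-2-en-1-yl)hexahydro-1H-indene-4,6(2H,5H)-dione (cis-fused; enolised), via keto ester 22 (not isolated)
Conditions: NaOMe (0.2 equiv), MeOH, 0 → 25 °C; evaporate; KOtBu (2.2 equiv), THF, 60 °C; then aq. HCl
Reagents that add atoms: none
Why: Strain-driven retro-Claisen opening of the 2-acylcyclobutanone by methoxide at the four-ring carbonyl, followed by Claisen cyclisation of the δ-keto ester through its side-chain enolate, should give the six-membered 1,3-dione, a net two-carbon ring expansion that leaves both quaternary centres untouched.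

Step 13
Reactants: 23 (3aS,7aS)-3a,7a-dimethyl-5-(2-methylprop-2-en-1-yl)hexahydro-1H-indene-4,6(2H,5H)-dione
Product: 24 (3aS,7aS)-3a,7a-dimethyl-5-(2-methylprop-2-en-1-yl)-4-oxo-2,3,3a,4,7,7a-hexahydro-1H-inden-6-yl trifluoromethanesulfonate
Conditions: Tf2O, Et3N, CH2Cl2, −78 °C
Reagents that add atoms: trifluoromethanesulfonic anhydride, O=S(=O)(OS(=O)(=O)C(F)(F)F)C(F)(F)F
Why: O-Sulfonylation of the dione enolate should occur at the oxygen on C6′, flanked by the C7′ methylene, and not at the oxygen on C4′ next to the quaternary C3a′, which gives the vinylogous acyl triflate with the ketone kept at C4′.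

Step 14
Reactants: 10 (2S)-2-(iodomethyl)-6-methoxy-2,8-dimethyl-3,4-dihydro-2H-chromene; 24 (3aS,7aS)-3a,7a-dimethyl-5-(2-methylprop-2-en-1-yl)-4-oxo-2,3,3a,4,7,7a-hexahydro-1H-inden-6-yl trifluoromethanesulfonate
Product: 25 (3aS,7aS)-6-{[(2S)-6-methoxy-2,8-dimethyl-3,4-dihydro-2H-chromen-2-yl]methyl}-3a,7a-dimethyl-5-(2-methylprop-2-en-1-yl)-1,2,3,3a,7,7a-hexahydro-4H-inden-4-one
Conditions: NiBr2(MeOCH2CH2OMe) (10 mol %), 4,4'-di-tert-butyl-2,2'-bipyridine (10 mol %), Zn powder (2 equiv), N,N-dimethylacetamide, 25 °C
Reagents that add atoms: none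
Why: In this nickel-catalysed reductive cross-electrophile coupling, zerovalent nickel inserts into the electron-poor vinyl triflate and the neopentyl iodide enters as an alkyl radical (no SN2 step and no carbanion, hence no β-elimination of the aryloxide), so reductive elimination should form the sp3–sp2 bond without touching any stereocentre.

Step 15
Reactants: 25 (3aS,7aS)-6-{[(2S)-6-methoxy-2,8-dimethyl-3,4-dihydro-2H-chromen-2-yl]methyl}-3a,7a-dimethyl-5-(2-methylprop-2-en-1-yl)-1,2,3,3a,7,7a-hexahydro-4H-inden-4-one
Product: 26 (3aS,7aS)-5-(2-hydroxy-2-methylpropyl)-6-{[(2S)-6-methoxy-2,8-dimethyl-3,4-dihydro-2H-chromen-2-yl]methyl}-3a,7a-dimethyl-1,2,3,3a,7,7a-hexahydro-4H-inden-4-one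
Conditions: Co(acac)2 (20 mol %), PhSiH3 (2 equiv), O2 (1 atm), iPrOH, 25 °C
Reagents that add atoms: dioxygen, O=O
Why: Mukaiyama hydration (hydrogen-atom transfer from a cobalt hydride, O2 capture, reduction) should add water with Markovnikov selectivity to the electron-neutral 1,1-disubstituted alkene, while the hindered, electron-poor tetrasubstituted enone is a poor hydrogen-atom acceptor.

**Compound list**

1 | (R)-2-methylglycidol, [(2R)-2-methyloxiran-2-yl]methanol | C1[C@@](C)(CO)O1 | starting material
2 | tert-butyldimethyl{[(2S)-2-methyloxiran-2-yl]methoxy}silane | C1[C@@](C)(CO[Si](C)(C)C(C)(C)C)O1 | intermediate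
3 | (2S)-1-[(tert-butyldimethylsilyl)oxy]-2-methylpent-4-en-2-ol | C=CC[C@@](C)(CO[Si](C)(C)C(C)(C)C)O | intermediate
4 | (2S)-1-[(tert-butyldimethylsilyl)oxy]-2-methyl-3-(1,2,4-trioxolan-3-yl)propan-2-ol (ozonide) | C1OOC(C[C@@](C)(CO[Si](C)(C)C(C)(C)C)O)O1 | intermediate
5 | (3S)-4-[(tert-butyldimethylsilyl)oxy]-3-methylbutane-1,3-diol | OCC[C@@](C)(CO[Si](C)(C)C(C)(C)C)O | intermediate
6 | (2S)-1-[(tert-butyldimethylsilyl)oxy]-4-iodo-2-methylbutan-2-ol | ICC[C@@](C)(CO[Si](C)(C)C(C)(C)C)O | intermediate
7 | 4-iodo-3-methylanisole (1-iodo-4-methoxy-2-methylbenzene) | COc1ccc(I)c(C)c1 | starting material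
8 | tert-butyl{[(2S)-6-methoxy-2,8-dimethyl-3,4-dihydro-2H-chromen-2-yl]methoxy}dimethylsilane | COc1cc(C)c2c(c1)CC[C@@](C)(CO[Si](C)(C)C(C)(C)C)O2 | intermediate
9 | [(2S)-6-methoxy-2,8-dimethyl-3,4-dihydro-2H-chromen-2-yl]methanol | COc1cc(C)c2c(c1)CC[C@@](C)(CO)O2 | intermediate
10 | (2S)-2-(iodomethyl)-6-methoxy-2,8-dimethyl-3,4-dihydro-2H-chromene | COc1cc(C)c2c(c1)CC[C@@](C)(CI)O2 | intermediate
11 | trans-2,5-dimethylpyrrolidine (one enantiomer; the structures of 11, 13 and 15–17 do not show its hand) | CC1CCC(C)N1 | starting material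
12 | propanoyl chloride | CCC(Cl)=O | starting material
13 | 1-(trans-2,5-dimethylpyrrolidin-1-yl)propan-1-one | CCC(=O)N1C(C)CCC1C | intermediate
14 | 5-bromo-2-methylpent-1-ene | C=C(C)CCCBr | starting material
15 | 1-(trans-2,5-dimethylpyrrolidin-1-yl)-2,6-dimethylhept-6-en-1-one (C2 epimers) | C=C(C)CCCC(C)C(=O)N1C(C)CCC1C | intermediate
16 | trans-1-(2,6-dimethylhepta-1,6-dien-1-ylidene)-2,5-dimethylpyrrolidin-1-ium trifluoromethanesulfonate | C=C(C)CCCC(C)=C=[N+]1C(C)CCC1C.[O-]S(=O)(=O)C(F)(F)F | intermediate
17 | trans-1-[(1S,5S)-1,5-dimethylbicyclo[3.2.0]heptan-6-ylidene]-2,5-dimethylpyrrolidin-1-ium trifluoromethanesulfonate | [N+]1(=C2[C@@]3(C)CCC[C@@]3(C)C2)C(C)CCC1C.[O-]S(=O)(=O)C(F)(F)F | intermediate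
18 | (1S,5S)-1,5-dimethylbicyclo[3.2.0]heptan-6-one | O=C1[C@@]2(C)CCC[C@@]2(C)C1 | intermediate
19 | 4-methylpent-4-enoic acid | C=C(C)CCC(=O)O | starting material
20 | 1-(1H-imidazol-1-yl)-4-methylpent-4-en-1-one | C=C(C)CCC(=O)n1ccnc1 | intermediate
21 | (1S,5S)-1,5-dimethyl-7-(4-methylpent-4-enoyl)bicyclo[3.2.0]heptan-6-one | O=C1[C@@]2(C)CCC[C@@]2(C)C1C(=O)CCC(C)=C | intermediate
22 | methyl (1S,2S)-1,2-dimethyl-2-(5-methyl-2-oxohex-5-en-1-yl)cyclopentane-1-carboxylate | COC(=O)[C@@]1(C)CCC[C@@]1(C)CC(=O)CCC(C)=C | intermediate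
23 | (3aS,7aS)-3a,7a-dimethyl-5-(2-methylprop-2-en-1-yl)hexahydro-1H-indene-4,6(2H,5H)-dione | O=C1[C@@]2(C)CCC[C@@]2(C)CC(=O)C1CC(C)=C | intermediate
24 | (3aS,7aS)-3a,7a-dimethyl-5-(2-methylprop-2-en-1-yl)-4-oxo-2,3,3a,4,7,7a-hexahydro-1H-inden-6-yl trifluoromethanesulfonate | O=C1[C@@]2(C)CCC[C@@]2(C)CC(OS(=O)(=O)C(F)(F)F)=C1CC(C)=C | intermediate
25 | (3aS,7aS)-6-{[(2S)-6-methoxy-2,8-dimethyl-3,4-dihydro-2H-chromen-2-yl]methyl}-3a,7a-dimethyl-5-(2-methylprop-2-en-1-yl)-1,2,3,3a,7,7a-hexahydro-4H-inden-4-one | COc1cc(C)c2c(c1)CC[C@@](C)(CC1=C(CC(C)=C)C(=O)[C@@]3(C)CCC[C@@]3(C)C1)O2 | intermediate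
26 | (3aS,7aS)-5-(2-hydroxy-2-methylpropyl)-6-{[(2S)-6-methoxy-2,8-dimethyl-3,4-dihydro-2H-chromen-2-yl]methyl}-3a,7a-dimethyl-1,2,3,3a,7,7a-hexahydro-4H-inden-4-one | COc1cc(C)c2c(c1)CC[C@@](C)(CC1=C(CC(C)(C)O)C(=O)[C@@]3(C)CCC[C@@]3(C)C1)O2 | target

**Step count and risks**

Total steps: 15. Longest linear sequence: 9 (steps 1–7, 14, 15); the hydrindenone branch (steps 8–13) is 6 steps.

Steps most likely to fail:

Step 5 (proposed new method). The γ-iodo tertiary alcohol may be lost to base-induced oxetane formation or Grob fragmentation before it reaches the palladacycle, or the ipso C–O reductive elimination may be too slow so that the arylpalladium is diverted. Fallback with known chemistry, setting out from 2 and returning at 8: commercial 4-bromo-3,5-dimethylanisole is brominated at one benzylic position (N-bromosuccinimide, radical initiator) to 2-bromo-1-(bromomethyl)-5-methoxy-3-methylbenzene F1. Magnesium in ether at 0 °C converts it into (2-bromo-5-methoxy-3-methylbenzyl)magnesium bromide F2, which opens epoxide 2 at its CH2 terminus under CuI catalysis to give (2S)-4-(2-bromo-5-methoxy-3-methylphenyl)-1-[(tert-butyldimethylsilyl)oxy]-2-methylbutan-2-ol F3. Intramolecular palladium-catalysed etherification of the aryl bromide by the tertiary alcohol (Pd(OAc)2, a di-tert-butyl(biaryl)phosphine, Cs2CO3, toluene, 80 °C) then forms the same O1–C8a bond and gives 8.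

Step 14. The neopentyl, β-aryloxy alkyl radical may fragment or dimerise faster than it is captured by nickel at the hindered, fully substituted vinyl position, so that homocoupling and reduction dominate. Fallback, setting out from 9 and returning at 25: 9 is oxidised (Dess–Martin periodinane) to (2S)-6-methoxy-2,8-dimethyl-3,4-dihydro-2H-chromene-2-carbaldehyde F4. Nozaki–Hiyama–Kishi coupling with triflate 24 (CrCl2, catalytic NiCl2, DMF) should give the allylic alcohol (3aS,7aS)-6-{hydroxy[(2S)-6-methoxy-2,8-dimethyl-3,4-dihydro-2H-chromen-2-yl]methyl}-3a,7a-dimethyl-5-(2-methylprop-2-en-1-yl)-1,2,3,3a,7,7a-hexahydro-4H-inden-4-one F5. This is converted with 1,1'-thiocarbonyldiimidazole into the O-allylic 1H-imidazole-1-carbothioate F6, and Barton–McCombie deoxygenation (Bu3SnH, radical initiator, toluene, 80 °C; any β,γ-unsaturated isomer is re-conjugated with a trace of acid) gives 25. No carbanion or dienolate next to the aryloxy-bearing C2 is generated at any point.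

Step 10. Facial discrimination by the auxiliary may be insufficient, so that the two quaternary centres form cleanly but in low enantiomeric purity. Fallback, setting out from 14 and returning at 18: the lithium enolate of N,N-dimethylpropanamide is alkylated with 14 to N,N,2,6-tetramethylhept-6-enamide F7. The same Tf2O/collidine keteniminium cycloaddition and hydrolysis give racemic cis-1,5-dimethylbicyclo[3.2.0]heptan-6-one F8. This is resolved by addition of lithiated (S)-N,S-dimethyl-S-phenylsulfoximine, chromatographic separation of the diastereomeric adducts and isolation of (1S,5S)-1,5-dimethyl-6-{[(S)-N-methyl-S-phenylsulfonimidoyl]methyl}bicyclo[3.2.0]heptan-6-ol F9. Thermolysis of F9 in toluene at 110 °C releases 18.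

Further compounds
F1 | step 5 | 2-bromo-1-(bromomethyl)-5-methoxy-3-methylbenzene | COc1cc(C)c(Br)c(CBr)c1
F2 | step 5 | (2-bromo-5-methoxy-3-methylbenzyl)magnesium bromide | COc1cc(C)c(Br)c(C[Mg]Br)c1
F3 | step 5 | (2S)-4-(2-bromo-5-methoxy-3-methylphenyl)-1-[(tert-butyldimethylsilyl)oxy]-2-methylbutan-2-ol | COc1cc(C)c(Br)c(c1)CC[C@@](C)(CO[Si](C)(C)C(C)(C)C)O
F4 | step 14 | (2S)-6-methoxy-2,8-dimethyl-3,4-dihydro-2H-chromene-2-carbaldehyde | COc1cc(C)c2c(c1)CC[C@@](C)(C=O)O2
F5 | step 14 | (3aS,7aS)-6-{hydroxy[(2S)-6-methoxy-2,8-dimethyl-3,4-dihydro-2H-chromen-2-yl]methyl}-3a,7a-dimethyl-5-(2-methylprop-2-en-1-yl)-1,2,3,3a,7,7a-hexahydro-4H-inden-4-one (carbinol epimers) | COc1cc(C)c2c(c1)CC[C@@](C)(C(O)C1=C(CC(C)=C)C(=O)[C@@]3(C)CCC[C@@]3(C)C1)O2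
F6 | step 14 | O-{[(3aS,7aS)-3a,7a-dimethyl-5-(2-methylprop-2-en-1-yl)-4-oxo-2,3,3a,4,7,7a-hexahydro-1H-inden-6-yl][(2S)-6-methoxy-2,8-dimethyl-3,4-dihydro-2H-chromen-2-yl]methyl} 1H-imidazole-1-carbothioate | COc1cc(C)c2c(c1)CC[C@@](C)(C(OC(=S)n1ccnc1)C1=C(CC(C)=C)C(=O)[C@@]3(C)CCC[C@@]3(C)C1)O2
F7 | step 10 | N,N,2,6-tetramethylhept-6-enamide | C=C(C)CCCC(C)C(=O)N(C)C
F8 | step 10 | racemic cis-1,5-dimethylbicyclo[3.2.0]heptan-6-one | O=C1C2(C)CCCC2(C)C1
F9 | step 10 | (1S,5S)-1,5-dimethyl-6-{[(S)-N-methyl-S-phenylsulfonimidoyl]methyl}bicyclo[3.2.0]heptan-6-ol | CN=[S@](=O)(CC1(O)C[C@]2(C)CCC[C@]12C)c1ccccc1
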